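Retrosynthesis: (a) the C5–propenyl bond is cut first, which takes C5 back to a phenol oxygen (used as its triflate); (b) the ring bond O1–C2 and the bond C3–C3a are then cut in one stroke, giving 2-methoxy-1,4-benzoquinone and (E)-1,2,3-trimethoxy-5-(prop-1-enyl)benzene; (c) last, the aryl–propenyl bond of that alkene.
Enabling feature: O1 (on C7a) and C5 are para on the benzo ring and C6 carries OMe, so with oxygen at C5 the ring is a methoxy-p-quinone. Its C1 carbonyl/OMe pair chelates titanium and turns the carbon that becomes C3a from a nucleophilic phenol ortho carbon into an electrophile, which joins the nucleophilic β-carbon of the propenylarene; C2, benzylic to the trimethoxyphenyl ring, holds the cation on which the quinone oxygen closes.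
Forward: the six-membered carbocycle is present from the start; the dihydrofuran ring is built on it in one operation (C3–C3a, then ring closure O1–C2, then aromatisation), and the propenyl side chain is joined last.
Stereochemistry: C3 comes from a chiral titanium TADDOLate (face selection in the C–C bond formation), C2 from C3 (trans closure), and both E double bonds from stereoretentive couplings of one (E)-propenylboronate.

Key step: step 2

Assumption: the route is written for whichever TADDOL enantiomer leads to the (3R) series; the sense of induction with this alkene is to be established on the first run, and the hand of the ligand is chosen accordingly, with nothing else changed.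

Step 1
Reactants: 1 5-bromo-1,2,3-trimethoxybenzene; 2 4,4,5,5-tetramethyl-2-[(E)-prop-1-enyl]-1,3,2-dioxaborolane ((E)-prop-1-enylboronic acid pinacol ester)
Product: 3 1,2,3-trimethoxy-5-[(E)-prop-1-enyl]benzene ((E)-isoelemicin)
Conditions: Pd(dppf)Cl2 (3 mol %), K2CO3, 1,4-dioxane/H2O (4:1), 85 °C
Reagents that add atoms: none
Why: Suzuki–Miyaura coupling of an aryl bromide with an (E)-alkenylboronate proceeds with retention of the alkene geometry, so the E double bond of 3 is taken over from 2.

Step 2
Reactants: 3 1,2,3-trimethoxy-5-[(E)-prop-1-enyl]benzene; 4 2-methoxy-1,4-benzoquinone (2-methoxycyclohexa-2,5-diene-1,4-dione)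
Product: 6 (2R,3R)-6-methoxy-3-methyl-2-(3,4,5-trimethoxyphenyl)-2,3-dihydro-1-benzofuran-5-ol, via titanium-bound benzylic cation/enolate zwitterion 5 (not isolated)
Conditions: TiCl2(TADDOLate) (2 equiv; made in the flask from TiCl4, Ti(OiPr)4 and the enantiomer of TADDOL that gives the (2R,3R) phenol), CH2Cl2, −78 °C to 0 °C; then H2O
Reagents that add atoms: none
Why: The titanium TADDOLate binds the C1 carbonyl oxygen and the C2 methoxy oxygen of quinone 4 as a chelate, the β-carbon of alkene 3 adds to quinone C5 (the β-position of the activated enone, the future C3a), and zwitterion 5 results, a titanium enolate tethered to a cation at the carbon benzylic to the trimethoxyphenyl ring. The C4 carbonyl oxygen then closes on this cation (bond O1–C2, five-membered ring, 5-exo-trig with respect to the quinoid C=C(aryl) bond of the cation), and loss of the proton at the ring-fusion carbon aromatises the six-membered ring to the phenol. The closest known reaction type is the titanium-promoted formal [3+2] cycloaddition of 2-alkoxy-1,4-benzoquinones with (E)-propenylbenzenes, in its asymmetric form with stoichiometric titanium TADDOLates. C3 is fixed in the C–C bond formation: the aryl groups of the TADDOLate shield one face of the chelated quinone, and the endo alignment of the trimethoxyphenyl ring over the quinone ties the alkene face to it. C2 is fixed in the closure by C3, the aryl group turning away from the C3 methyl group (trans), and reversible ionisation of the benzylic C–O bond under the Lewis acid would correct a cis isomer without touching C3. The step needs attack at quinone C5 and not at C3 or C6, secured by the methoxy group (it makes C3 an unreactive vinylogous ester carbon and steers the chelate to the C1 carbonyl), and closure through oxygen and not through carbon, secured by warming to 0 °C, which keeps closure at carbon reversible while aromatisation is the only irreversible exit.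

Step 3
Reactants: 6 (2R,3R)-6-methoxy-3-methyl-2-(3,4,5-trimethoxyphenyl)-2,3-dihydro-1-benzofuran-5-ol
Product: 7 (2R,3R)-6-methoxy-3-methyl-2-(3,4,5-trimethoxyphenyl)-2,3-dihydro-1-benzofuran-5-yl trifluoromethanesulfonate
Conditions: Tf2O, pyridine, CH2Cl2, 0 °C
Reagents that add atoms: trifluoromethanesulfonic anhydride (Tf2O), O=S(=O)(OS(=O)(=O)C(F)(F)F)C(F)(F)F
Why: O-Sulfonylation of the only free hydroxyl group (phenol triflation) turns the C5 oxygen, which the quinone chemistry required, into a leaving group for cross-coupling, and no stereocenter is touched.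

Step 4
Reactants: 7 (2R,3R)-6-methoxy-3-methyl-2-(3,4,5-trimethoxyphenyl)-2,3-dihydro-1-benzofuran-5-yl trifluoromethanesulfonate; 2 4,4,5,5-tetramethyl-2-[(E)-prop-1-enyl]-1,3,2-dioxaborolane
Product: 8 (2R,3R)-6-methoxy-3-methyl-5-[(E)-prop-1-enyl]-2-(3,4,5-trimethoxyphenyl)-2,3-dihydro-1-benzofuran (target)
Conditions: Pd(OAc)2 (5 mol %), SPhos (10 mol %), K3PO4, THF/H2O (10:1), 65 °C
Reagents that add atoms: none
Why: Suzuki–Miyaura coupling of an aryl triflate with the (E)-alkenylboronate, with an electron-rich biarylphosphine chosen because the triflate is electron-rich and flanked by an ortho methoxy group, retains the alkene geometry of 2 and leaves C2 and C3 untouched.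

Compound list
1 | 5-bromo-1,2,3-trimethoxybenzene | COc1cc(Br)cc(OC)c1OC | starting material
2 | 4,4,5,5-tetramethyl-2-[(E)-prop-1-enyl]-1,3,2-dioxaborolane | C/C=C/B1OC(C)(C)C(C)(C)O1 | starting material
3 | 1,2,3-trimethoxy-5-[(E)-prop-1-enyl]benzene | C/C=C/c1cc(OC)c(OC)c(OC)c1 | intermediate
4 | 2-methoxy-1,4-benzoquinone | COC1=CC(=O)C=CC1=O | starting material
5 | zwitterion (titanium on the enolate oxygen, drawn metal-free): the (3,4,5-trimethoxyphenyl)methylium carbon is bonded to CH(CH3), which is bonded to the sp3 ring carbon (quinone C5) of the 2-methoxy-4-oxocyclohexadien-1-olate; the CH(CH3) centre already has the configuration of C3 in 6, and the sp3 ring centre, drawn for the endo approach, is lost on aromatisation | COc1cc(cc(OC)c1OC)[CH+][C@H](C)[C@H]1C=C([O-])C(OC)=CC1=O | intermediate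
6 | (2R,3R)-6-methoxy-3-methyl-2-(3,4,5-trimethoxyphenyl)-2,3-dihydro-1-benzofuran-5-ol (trans) | Oc1cc2c(cc1OC)O[C@@H](c1cc(OC)c(OC)c(OC)c1)[C@@H]2C | intermediate
7 | (2R,3R)-6-methoxy-3-methyl-2-(3,4,5-trimethoxyphenyl)-2,3-dihydro-1-benzofuran-5-yl trifluoromethanesulfonate | O=S(=O)(Oc1cc2c(cc1OC)O[C@@H](c1cc(OC)c(OC)c(OC)c1)[C@@H]2C)C(F)(F)F | intermediate
8 | (2R,3R)-6-methoxy-3-methyl-5-[(E)-prop-1-enyl]-2-(3,4,5-trimethoxyphenyl)-2,3-dihydro-1-benzofuran | C/C=C/c1cc2c(cc1OC)O[C@@H](c1cc(OC)c(OC)c(OC)c1)[C@@H]2C | target

Total step count: 4. Longest linear sequence: 4 steps (1 → 3 → 6 → 7 → 8).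

Steps most likely to fail

Step 2. The face selection in the C–C bond formation at the chelated quinone may be insufficient, which would erode the enantiomeric purity of C3. Part of zwitterion 5 may also be diverted into closure at carbon instead of at oxygen. The fallback sets out from 3 (with 4) and comes back at 6. The same union with the achiral promoter made from TiCl4 and Ti(OiPr)4 (1:1, CH2Cl2, −78 °C to room temperature) should give the racemic trans phenol F1. Acylation with (1S)-camphanic chloride (Et3N, DMAP, CH2Cl2) should give the two diastereomeric esters, the (2R,3R)-camphanate F2 and the (2S,3S)-camphanate F3, which are separated by crystallisation or chromatography. Cleavage of F2 with LiOH in THF/H2O returns 6. The absolute configuration then comes from a resolution and not from the titanium ligand.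

Step 4. Coupling at the electron-rich, ortho-methoxy triflate may be slow, so that hydrolytic S–O cleavage back to the phenol and protodeboronation of the alkenylboronate compete. The fallback sets out from 7 and comes back at 8. Reductive carbonylation of 7 (Pd(OAc)2, dppp, CO/H2 1:1, pyridine, DMF, 90 °C) should give the aldehyde F4. Julia–Kocienski olefination of F4 with 5-(ethylsulfonyl)-1-phenyl-1H-tetrazole (KN(SiMe3)2, DME, −60 °C to room temperature) then builds the (E)-propenyl group of 8, so the side-chain geometry comes from an olefination and no boron reagent is needed.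

Step 1. The alkene geometry may be partly lost through palladium hydride addition and elimination, or the boronate may be protodeboronated; any Z alkene would be carried into the key step. The fallback sets out from 1 and comes back at 3. Bromine–lithium exchange (n-BuLi, THF, −78 °C) and addition to propanal should give the carbinol F5. Acid-catalysed dehydration of F5 (TsOH cat., toluene, 80 °C) gives 3 as the thermodynamically preferred E isomer.

Further compounds
F1 | step 2 | racemic trans-6-methoxy-3-methyl-2-(3,4,5-trimethoxyphenyl)-2,3-dihydro-1-benzofuran-5-ol (both enantiomers) | Oc1cc2c(cc1OC)O[C@@H](c1cc(OC)c(OC)c(OC)c1)[C@@H]2C.Oc1cc2c(cc1OC)O[C@H](c1cc(OC)c(OC)c(OC)c1)[C@H]2C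
F2 | step 2 | (2R,3R)-6-methoxy-3-methyl-2-(3,4,5-trimethoxyphenyl)-2,3-dihydro-1-benzofuran-5-yl (1S,4R)-4,7,7-trimethyl-3-oxo-2-oxabicyclo[2.2.1]heptane-1-carboxylate | O=C(Oc1cc2c(cc1OC)O[C@@H](c1cc(OC)c(OC)c(OC)c1)[C@@H]2C)[C@@]12CC[C@@](C)(C(=O)O1)C2(C)C
F3 | step 2 | (2S,3S)-6-methoxy-3-methyl-2-(3,4,5-trimethoxyphenyl)-2,3-dihydro-1-benzofuran-5-yl (1S,4R)-4,7,7-trimethyl-3-oxo-2-oxabicyclo[2.2.1]heptane-1-carboxylate | O=C(Oc1cc2c(cc1OC)O[C@H](c1cc(OC)c(OC)c(OC)c1)[C@H]2C)[C@@]12CC[C@@](C)(C(=O)O1)C2(C)C
F4 | step 4 | (2R,3R)-6-methoxy-3-methyl-2-(3,4,5-trimethoxyphenyl)-2,3-dihydro-1-benzofuran-5-carbaldehyde | O=Cc1cc2c(cc1OC)O[C@@H](c1cc(OC)c(OC)c(OC)c1)[C@@H]2C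
F5 | step 1 | 1-(3,4,5-trimethoxyphenyl)propan-1-ol (racemic) | CCC(O)c1cc(OC)c(OC)c(OC)c1
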